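| flask | substrate | partner | temperature | remark | time |
|---|---|---|---|---|---|
| teal | 1 M | 0.72 equiv | −42 °C | run made earlier |  |
| ochre | 1 M | 1.4 equiv | −26 °C | run made earlier |  |
| grey | 1 M | 2.5 equiv | −42 °C | run made earlier |  |
| Tuesday's | 1.0 M | 3.00 equiv |  | at −20 °C until 2.5 h, from then on at −50 °C | 12 h |
| Monday's | 1.0 M | 0.750 equiv |  | at −20 °C throughout | 3.0 h |

| run | time / h | target / % | substrate / % |
|---|---|---|---|
| teal | 4.00 | 3.3 | 97.3 |
| teal | 8.00 | 7.2 | 93.8 |
| teal | 15.0 | 10.3 | 90.0 |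
| teal | 20.0 | 12.8 | 85.7 |
| teal | 25.0 | 14.2 | 82.4 |
| ochre | 0.833 | 8.2 | 91.3 |
| ochre | 2.00 | 16.5 | 81.8 |
| ochre | 4.00 | 26.8 | 68.8 |
| ochre | 6.00 | 33.0 | 55.6 |
| ochre | 8.00 | 42.0 | 46.5 |
| grey | 2.50 | 5.6 | 94.5 |
| grey | 6.00 | 14.4 | 85.4 |
| grey | 12.0 | 26.7 | 74.3 |
| grey | 20.0 | 38.3 | 62.0 |
| grey | 25.0 | 42.9 | 51.8 |

(standard deviation of a reading: 1 percentage point)

- in a conversion other conformer counts as not yet reacted

- which of the two ends with the higher amount of target, in percent of the substrate charged ("neither" if they lie within 2 percentage points) (Tuesday's / Monday's / neither)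
- target at the end, in percent of the substrate charged, Tuesday's
- target at the end, in percent of the substrate charged, Monday's

The late hours of Tuesday's flask were my question: 9.50 h at −50 °C after 2.5 h at −20 °C. I took the rate of target as k·[substrate]·[partner] and held partner at its charge (pseudo-first-order), so that target is one minus exp(−D), with D = k·[partner]·time. The grey run at 12.0 h read as k = 0.0104 M⁻¹ h⁻¹ at −42 °C, and the ochre run at 2.00 h as 0.0644 M⁻¹ h⁻¹ at −26 °C. Taking ln k as straight in temperature, I got k = 0.128 M⁻¹ h⁻¹ at −20 °C, and a cold hour was worth w = 0.0325 of a warm hour.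

Two extreme flasks were easy. Frozen at the change, Tuesday's flask gave 61.7 % target; kept warm for 12 h, it gave 99.0 %. Before any side loss, my reckoning put the real flask between them, nearer the frozen one. Its warm-equivalent time 2.81 h, the warm hours plus each cold hour counted at w, stood much closer to 2.5 h than to 12 h. That gave 65.9 %. The ochre run ended 11.5 % short of its charge in target plus substrate, and taking that off left me at 54.4 %. Monday's flask, reckoned the same way before any loss, gave 25.0 %, less than my Tuesday's figure.

The forecast said 52 % for Tuesday's, below mine, and 19 % for Monday's, so Tuesday's ahead: "The cold 9.5 h then adds only about 4%".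

The flasks ended at 54.0 % target on Tuesday's and 18.6 % on Monday's, so Tuesday's is higher.

    substrate ⇌ other conformer (K = 2.14, k = 1.51 × 10⁻⁵ s⁻¹, Ea = 93.0 kJ mol⁻¹, ΔH = −13.0 kJ mol⁻¹)
    substrate + partner → target (k = 3.40 × 10⁻⁵ M⁻¹ s⁻¹, Ea = 55.0 kJ mol⁻¹)
    partner + other conformer → isomer of the product A (k = 2.25 × 10⁻⁵ M⁻¹ s⁻¹, Ea = 67.0 kJ mol⁻¹)
    partner → decomposition product (k = 3.16 × 10⁻⁸ s⁻¹, Ea = 105 kJ mol⁻¹)
    target ⇌ isomer of the product B (K = 0.561, k = 7.81 × 10⁻⁶ s⁻¹, Ea = 86.0 kJ mol⁻¹, ΔH = 5.00 kJ mol⁻¹)
    (constants at −20 °C)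

At −20 °C in Tuesday's flask, the half-life of substrate by the step to target alone, the other concentrations as charged, was 1.9 h, far shorter than the 25 h of target by its forward step to isomer of the product B alone. The cold stretch, priced at 0.310 h of warm time, added 3.1 percentage points. A neighbouring flask, Monday's with 3.00 equiv of partner, stays warm, so its warm-equivalent time is 3.00 h, and the same reckoning gives 56.8 %; it holds 55.4 % target.

The runs are simulated with made-up constants, noise included.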